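**Retrosynthetic overview**

1. Numbering used here: ring C1 (C=O), C2 (C–Me, oxirane), C3 (oxirane CH), C4 (CH2), C5 (CH carrying the side chain), C6 (CH–O-senecioyl); side chain C7(=CH2)–C8H(O-angeloyl)–CH2–CH=CMe2.
2. Endgame: the oxirane (second ring, formed last) comes from the cyclohexenone by Luche reduction, hydroxyl-directed epoxidation and re-oxidation, which places it cis to the C5 side chain; the two esters go on one after the other, C6 first and C8 later.
3. Side chain: the C5–C7 bond is made by nickel-catalysed decarboxylative alkenylation of a ring carboxylic acid with an alkenylzinc that already carries C8 (set by enantioselective allylation of 2-bromoacrolein).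
4. Ring (first ring): a one-flask [3+3] annulation makes C4–C5 and C1–C2. The dianion of a malate-derived hydroxy Weinreb amide (enolate carbon C5, acyl carbon C1) meets (Z)-1-bromo-3-iodobut-2-ene (allylic C4, vinylic C2).
5. Enabling feature: the ring segment C1(=O)–C6H(O)–C5 of the cyclohexanone is an α-oxygenated acyl unit with C5 β to the C6 oxygen, which is the (S)-malate skeleton; its extra carboxyl makes C5 an enolate carbon and later leaves as CO2. The rest of the ring, C2(Me)–C3–C4, is a (Z)-but-2-ene-1,3-diyl unit once the oxirane is taken back to the enone.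

Key step: step 5

Assumption: but-2-yn-1-ol, the acetonide of (S)-malic acid and 2-bromoacrolein are taken as purchasable; the atom numbering of the overview is used throughout.

**Route**

Step 1
Reactants: 1 but-2-yn-1-ol
Product: 3 (2Z)-3-iodobut-2-en-1-ol, via cyclic alkenylalanate 2 (not isolated)
Conditions: NaAlH2(OCH2CH2OMe)2 (Red-Al), THF, 0 °C to rt; then I2, −78 to 0 °C; aq. Rochelle salt, Na2S2O3
Reagents that add atoms: iodine, II
Why: Hydroxyl-directed trans-hydroalumination of the propargylic alcohol puts aluminium on C3 in a five-membered alanate, and iodinolysis with retention should give the Z alkenyl iodide (hydroalumination–iodination).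

Step 2
Reactants: 3 (2Z)-3-iodobut-2-en-1-ol
Product: 4 (2Z)-1-bromo-3-iodobut-2-ene
Conditions: CBr4, PPh3, CH2Cl2, 0 °C
Reagents that add atoms: carbon tetrabromide, BrC(Br)(Br)Br
Why: Appel bromination of the primary allylic alcohol proceeds under neutral conditions and should leave the alkene geometry and the alkenyl iodide untouched.

Step 3
Reactants: 5 2-[(4S)-2,2-dimethyl-5-oxo-1,3-dioxolan-4-yl]acetic acid
Product: 6 tert-butyl 2-[(4S)-2,2-dimethyl-5-oxo-1,3-dioxolan-4-yl]acetate
Conditions: tert-butyl 2,2,2-trichloroacetimidate (2 equiv), CH2Cl2/cyclohexane, rt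
Reagents that add atoms: tert-butyl 2,2,2-trichloroacetimidate, CC(C)(C)OC(=N)C(Cl)(Cl)Cl
Why: Imidate esterification of the free acid gives the tert-butyl ester without base, so the dioxolanone and its stereocentre should be unaffected.

Step 4
Reactants: 6 tert-butyl 2-[(4S)-2,2-dimethyl-5-oxo-1,3-dioxolan-4-yl]acetate
Product: 7 tert-butyl (3S)-3-hydroxy-4-[methoxy(methyl)amino]-4-oxobutanoate
Conditions: MeNH(OMe)·HCl, i-PrMgCl, THF, −20 to 0 °C; aq. NH4Cl
Reagents that add atoms: N,O-dimethylhydroxylamine hydrochloride, CNOC.Cl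
Why: The magnesium amide opens the activated dioxolanone carbonyl (Weinreb amide formation from an ester) and acetone is lost from the hemiketal, while the tert-butyl ester is inert and the carbinol centre is not touched.

Step 5
Reactants: 7 tert-butyl (3S)-3-hydroxy-4-[methoxy(methyl)amino]-4-oxobutanoate; 4 (2Z)-1-bromo-3-iodobut-2-ene
Product: 9 tert-butyl (1R,6S)-6-hydroxy-4-methyl-5-oxocyclohex-3-ene-1-carboxylate, via C-alkylated lithium alkoxide 8 (not isolated)
Conditions: LiN(i-Pr)2 (2.1 equiv), THF, −78 to −20 °C; 4, −78 to −15 °C; then n-Bu3MgLi (1.2 equiv, from n-BuMgCl + 2 n-BuLi), −78 to 0 °C; aq. NH4Cl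
Reagents that add atoms: none
Why: Double deprotonation of 7 gives the chelated lithium alkoxide–ester enolate (Fráter–Seebach dianion), whose C5 displaces the primary allylic bromide of 4 (SN2) to make the C4–C5 bond; iodine–magnesium exchange on the (Z)-alkenyl iodide of 8 with retention then gives an alkenylmagnesium whose C2 adds to the Weinreb carbonyl C1, and the magnesium-chelated tetrahedral adduct releases the ketone only on work-up. The closest known reaction types are the Fráter–Seebach alkylation of malate dianions with allylic halides and the halogen–metal-exchange-triggered cycloacylation (Parham-type cyclisation) of alkenyl halides onto Weinreb amides, and the two can share a flask because hindered diisopropylamine is deprotonated only slowly by organomagnesium species. The one ring that closes, the cyclohexenone, does so in the 6-exo-trig mode, the Z geometry of the alkenylmetal holding C2 cis to the C3–C4 tether. The new stereocentre C5 is set anti to the C6 oxygen because the allylic bromide approaches the lithium-bridged six-membered chelate on the face opposite the C6 carboxamide; C6 is carried over unchanged from (S)-malic acid, and C5 is in any case re-formed in step 11. The step needs C-alkylation without SN2′ transposition (primary bromide, chelated enolate) and six-ring acylation at the amide rather than five-ring attack on the ester, which the inertness of the tert-butyl ester towards organomagnesium below 0 °C and the chelating acceptor character of the Weinreb amide should secure, the stable chelate also preventing over-addition.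

Step 6
Reactants: 9 tert-butyl (1R,6S)-6-hydroxy-4-methyl-5-oxocyclohex-3-ene-1-carboxylate
Product: 10 tert-butyl (1R,6S)-4-methyl-6-[(3-methylbut-2-enoyl)oxy]-5-oxocyclohex-3-ene-1-carboxylate
Conditions: 3-methylbut-2-enoyl chloride, pyridine, 4-(dimethylamino)pyridine (cat.), CH2Cl2, 0 °C
Reagents that add atoms: 3-methylbut-2-enoyl chloride, CC(C)=CC(=O)Cl
Why: O-acylation of the secondary alcohol with the acid chloride under a weak base at low temperature should install the senecioate without β-elimination or deconjugation, the stereocentres staying as they are.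

Step 7
Reactants: 10 tert-butyl (1R,6S)-4-methyl-6-[(3-methylbut-2-enoyl)oxy]-5-oxocyclohex-3-ene-1-carboxylate
Product: 11 (1R,6S)-4-methyl-6-[(3-methylbut-2-enoyl)oxy]-5-oxocyclohex-3-ene-1-carboxylic acid
Conditions: CF3CO2H/CH2Cl2 (1:4), 0 °C to rt
Reagents that add atoms: none
Why: Acidolysis of the tert-butyl ester (loss of 2-methylpropene) frees the acid under conditions that the enone and the senecioate should tolerate.

Step 8
Reactants: 12 2-bromoprop-2-enal
Product: 13 (3S)-2-bromohexa-1,5-dien-3-ol
Conditions: allylboronic acid pinacol ester, (S)-3,3′-bis(2,4,6-triisopropylphenyl)-1,1′-binaphthyl-2,2′-diyl hydrogen phosphate (5 mol %), toluene, −30 °C; aqueous work-up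
Reagents that add atoms: allylboronic acid pinacol ester, C=CCB1OC(C)(C)C(C)(C)O1
Why: Chiral phosphoric acid-catalysed allylboration through a closed six-membered transition state, in which the (S)-acid should direct the allyl group to the Si face of the aldehyde and so set the (S)-carbinol that becomes C8.

Step 9
Reactants: 13 (3S)-2-bromohexa-1,5-dien-3-ol
Product: 14 (3S)-2-bromo-6-methylhepta-1,5-dien-3-ol
Conditions: 2-methylbut-2-ene (excess), second-generation Grubbs catalyst (3 mol %), CH2Cl2, 40 °C
Reagents that add atoms: 2-methylbut-2-ene, CC=C(C)C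
Why: Olefin cross-metathesis of the terminal alkene with 2-methylbut-2-ene builds the prenyl terminus, while the 2-bromo-1,1-disubstituted alkene is too hindered and electron-poor to take part.

Step 10
Reactants: 14 (3S)-2-bromo-6-methylhepta-1,5-dien-3-ol
Product: 15 {[(3S)-2-bromo-6-methylhepta-1,5-dien-3-yl]oxy}(tert-butyl)dimethylsilane
Conditions: TBSCl, imidazole, DMF, rt
Reagents that add atoms: tert-butyldimethylsilyl chloride, CC(C)(C)[Si](C)(C)Cl
Why: Silylation turns the carbinol oxygen into a poor leaving group, so that the alkenylmetal made next to it should not eliminate to an allene.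

Step 11
Reactants: 11 (1R,6S)-4-methyl-6-[(3-methylbut-2-enoyl)oxy]-5-oxocyclohex-3-ene-1-carboxylic acid; 15 {[(3S)-2-bromo-6-methylhepta-1,5-dien-3-yl]oxy}(tert-butyl)dimethylsilane
Product: 18 (1S,6S)-6-{(3S)-3-[(tert-butyldimethylsilyl)oxy]-6-methylhepta-1,5-dien-2-yl}-3-methyl-2-oxocyclohex-3-en-1-yl 3-methylbut-2-enoate, via N-acyloxyphthalimide ester 16 (not isolated), via alkenylzinc chloride 17 (not isolated)
Conditions: 11, N-hydroxyphthalimide, N,N′-diisopropylcarbodiimide, 4-(dimethylamino)pyridine (cat.), CH2Cl2, rt; separately 15, t-BuLi (2.0 equiv), Et2O, −78 °C, then ZnCl2, THF; then Ni(acac)2 (10 mol %), 2,2′-bipyridine (10 mol %), THF/DMF, rt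
Reagents that add atoms: none
Why: Nickel-catalysed decarboxylative alkenylation of a redox-active ester: electron transfer to 16 releases CO2 and phthalimide, the secondary C5 radical is captured by the alkenylnickel species formed from 17, and reductive elimination gives the C5–C7 bond, which should form trans to the C6 ester on the planar ring radical for steric reasons, so that C5 is set here whatever its configuration in 11.

Step 12
Reactants: 18 (1S,6S)-6-{(3S)-3-[(tert-butyldimethylsilyl)oxy]-6-methylhepta-1,5-dien-2-yl}-3-methyl-2-oxocyclohex-3-en-1-yl 3-methylbut-2-enoate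
Product: 19 (1S,6S)-6-[(3S)-3-hydroxy-6-methylhepta-1,5-dien-2-yl]-3-methyl-2-oxocyclohex-3-en-1-yl 3-methylbut-2-enoate
Conditions: HF·pyridine, pyridine, THF, 0 °C to rt
Reagents that add atoms: none
Why: Fluoride-mediated desilylation under buffered conditions should free the C8 alcohol without touching the enone, the ester or the α-acyloxy ketone.

Step 13
Reactants: 19 (1S,6S)-6-[(3S)-3-hydroxy-6-methylhepta-1,5-dien-2-yl]-3-methyl-2-oxocyclohex-3-en-1-yl 3-methylbut-2-enoate
Product: 20 (3S)-6-methyl-2-{(1S,2S)-4-methyl-2-[(3-methylbut-2-enoyl)oxy]-3-oxocyclohex-4-en-1-yl}hepta-1,5-dien-3-yl (2Z)-2-methylbut-2-enoate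
Conditions: (Z)-2-methylbut-2-enoic acid, 2,4,6-trichlorobenzoyl chloride, Et3N, toluene, rt; then 19, 75 °C
Reagents that add atoms: (Z)-2-methylbut-2-enoic acid (angelic acid), C/C=C(/C)C(=O)O
Why: Yamaguchi esterification through the mixed anhydride without a nucleophilic catalyst is the acyl transfer expected to deliver the angeloyl group to the hindered carbinol with its Z geometry intact and with retention at C8.

Step 14
Reactants: 20 (3S)-6-methyl-2-{(1S,2S)-4-methyl-2-[(3-methylbut-2-enoyl)oxy]-3-oxocyclohex-4-en-1-yl}hepta-1,5-dien-3-yl (2Z)-2-methylbut-2-enoate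
Product: 21 (3S)-2-{(1S,2S,3S)-3-hydroxy-4-methyl-2-[(3-methylbut-2-enoyl)oxy]cyclohex-4-en-1-yl}-6-methylhepta-1,5-dien-3-yl (2Z)-2-methylbut-2-enoate
Conditions: NaBH4, CeCl3·7H2O, MeOH, −78 °C
Reagents that add atoms: none
Why: Luche 1,2-reduction, in which axial hydride delivery to the half-chair with equatorial C5 and C6 substituents should give the pseudo-equatorial C1 alcohol, trans to the C6 ester and cis to the C5 side chain.

Step 15
Reactants: 21 (3S)-2-{(1S,2S,3S)-3-hydroxy-4-methyl-2-[(3-methylbut-2-enoyl)oxy]cyclohex-4-en-1-yl}-6-methylhepta-1,5-dien-3-yl (2Z)-2-methylbut-2-enoate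
Product: 22 (3S)-2-{(1R,2R,3S,4S,6S)-2-hydroxy-1-methyl-3-[(3-methylbut-2-enoyl)oxy]-7-oxabicyclo[4.1.0]heptan-4-yl}-6-methylhepta-1,5-dien-3-yl (2Z)-2-methylbut-2-enoate
Conditions: VO(acac)2 (5 mol %), t-BuOOH (decane solution), CH2Cl2, 0 °C to rt
Reagents that add atoms: tert-butyl hydroperoxide, CC(C)(C)OO
Why: Vanadium-catalysed hydroxyl-directed epoxidation delivers oxygen to the ring alkene syn to the C1 hydroxyl, hence cis to the C5 side chain, and should leave the isolated and the ester-conjugated alkenes alone because they lack a directing hydroxyl.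

Step 16
Reactants: 22 (3S)-2-{(1R,2R,3S,4S,6S)-2-hydroxy-1-methyl-3-[(3-methylbut-2-enoyl)oxy]-7-oxabicyclo[4.1.0]heptan-4-yl}-6-methylhepta-1,5-dien-3-yl (2Z)-2-methylbut-2-enoate
Product: 23 (3S)-6-methyl-2-{(1S,3S,4S,6S)-1-methyl-3-[(3-methylbut-2-enoyl)oxy]-2-oxo-7-oxabicyclo[4.1.0]heptan-4-yl}hepta-1,5-dien-3-yl (2Z)-2-methylbut-2-enoate
Conditions: Dess–Martin periodinane, NaHCO3, CH2Cl2, 0 °C to rt
Reagents that add atoms: none
Why: Dess–Martin oxidation of the secondary epoxy alcohol under buffered, non-basic conditions should give the epoxy ketone without opening the oxirane or epimerising C6.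

**Compound list**

1 | but-2-yn-1-ol | CC#CCO | starting material
2 | sodium 2,2-bis(2-methoxyethoxy)-3-methyl-2,5-dihydro-1,2-oxaluminol-2-uide (cyclic alkenylalanate) | [Na+].COCCO[Al-]1(OCCOC)OCC=C1C | intermediate
3 | (2Z)-3-iodobut-2-en-1-ol | OC/C=C(/C)I | intermediate
4 | (2Z)-1-bromo-3-iodobut-2-ene | BrC/C=C(/C)I | intermediate
5 | 2-[(4S)-2,2-dimethyl-5-oxo-1,3-dioxolan-4-yl]acetic acid | CC1(C)O[C@@H](CC(=O)O)C(=O)O1 | starting material
6 | tert-butyl 2-[(4S)-2,2-dimethyl-5-oxo-1,3-dioxolan-4-yl]acetate | CC1(C)O[C@@H](CC(=O)OC(C)(C)C)C(=O)O1 | intermediate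
7 | tert-butyl (3S)-3-hydroxy-4-[methoxy(methyl)amino]-4-oxobutanoate | CON(C)C(=O)[C@@H](O)CC(=O)OC(C)(C)C | intermediate
8 | lithium alkoxide of tert-butyl (2R,3S)-3-hydroxy-2-[(2Z)-3-iodobut-2-en-1-yl]-4-[methoxy(methyl)amino]-4-oxobutanoate | [Li+].CC(C)(C)OC(=O)[C@@H]([C@H]([O-])C(=O)N(C)OC)C/C=C(/C)I | intermediate
9 | tert-butyl (1R,6S)-6-hydroxy-4-methyl-5-oxocyclohex-3-ene-1-carboxylate | CC(C)(C)OC(=O)[C@@H]1CC=C(C)C(=O)[C@H]1O | intermediate
10 | tert-butyl (1R,6S)-4-methyl-6-[(3-methylbut-2-enoyl)oxy]-5-oxocyclohex-3-ene-1-carboxylate | CC(C)(C)OC(=O)[C@@H]1CC=C(C)C(=O)[C@H]1OC(=O)C=C(C)C | intermediate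
11 | (1R,6S)-4-methyl-6-[(3-methylbut-2-enoyl)oxy]-5-oxocyclohex-3-ene-1-carboxylic acid | OC(=O)[C@@H]1CC=C(C)C(=O)[C@H]1OC(=O)C=C(C)C | intermediate
12 | 2-bromoprop-2-enal (2-bromoacrolein) | C=C(Br)C=O | starting material
13 | (3S)-2-bromohexa-1,5-dien-3-ol | C=C(Br)[C@H](CC=C)O | intermediate
14 | (3S)-2-bromo-6-methylhepta-1,5-dien-3-ol | C=C(Br)[C@H](CC=C(C)C)O | intermediate
15 | {[(3S)-2-bromo-6-methylhepta-1,5-dien-3-yl]oxy}(tert-butyl)dimethylsilane | C=C(Br)[C@H](CC=C(C)C)O[Si](C)(C)C(C)(C)C | intermediate
16 | 1,3-dioxoisoindolin-2-yl (1R,6S)-4-methyl-6-[(3-methylbut-2-enoyl)oxy]-5-oxocyclohex-3-ene-1-carboxylate | O=C(ON1C(=O)c2ccccc2C1=O)[C@@H]1CC=C(C)C(=O)[C@H]1OC(=O)C=C(C)C | intermediate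
17 | {(3S)-3-[(tert-butyldimethylsilyl)oxy]-6-methylhepta-1,5-dien-2-yl}zinc chloride | C=C([Zn]Cl)[C@H](CC=C(C)C)O[Si](C)(C)C(C)(C)C | intermediate
18 | (1S,6S)-6-{(3S)-3-[(tert-butyldimethylsilyl)oxy]-6-methylhepta-1,5-dien-2-yl}-3-methyl-2-oxocyclohex-3-en-1-yl 3-methylbut-2-enoate | C=C([C@H](CC=C(C)C)O[Si](C)(C)C(C)(C)C)[C@@H]1CC=C(C)C(=O)[C@H]1OC(=O)C=C(C)C | intermediate
19 | (1S,6S)-6-[(3S)-3-hydroxy-6-methylhepta-1,5-dien-2-yl]-3-methyl-2-oxocyclohex-3-en-1-yl 3-methylbut-2-enoate | C=C([C@H](CC=C(C)C)O)[C@@H]1CC=C(C)C(=O)[C@H]1OC(=O)C=C(C)C | intermediate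
20 | (3S)-6-methyl-2-{(1S,2S)-4-methyl-2-[(3-methylbut-2-enoyl)oxy]-3-oxocyclohex-4-en-1-yl}hepta-1,5-dien-3-yl (2Z)-2-methylbut-2-enoate | C=C([C@H](CC=C(C)C)OC(=O)/C(C)=C\C)[C@@H]1CC=C(C)C(=O)[C@H]1OC(=O)C=C(C)C | intermediate
21 | (3S)-2-{(1S,2S,3S)-3-hydroxy-4-methyl-2-[(3-methylbut-2-enoyl)oxy]cyclohex-4-en-1-yl}-6-methylhepta-1,5-dien-3-yl (2Z)-2-methylbut-2-enoate | C=C([C@H](CC=C(C)C)OC(=O)/C(C)=C\C)[C@@H]1CC=C(C)[C@H](O)[C@H]1OC(=O)C=C(C)C | intermediate
22 | (3S)-2-{(1R,2R,3S,4S,6S)-2-hydroxy-1-methyl-3-[(3-methylbut-2-enoyl)oxy]-7-oxabicyclo[4.1.0]heptan-4-yl}-6-methylhepta-1,5-dien-3-yl (2Z)-2-methylbut-2-enoate | C=C([C@H](CC=C(C)C)OC(=O)/C(C)=C\C)[C@@H]1C[C@@H]2O[C@]2(C)[C@H](O)[C@H]1OC(=O)C=C(C)C | intermediate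
23 | (3S)-6-methyl-2-{(1S,3S,4S,6S)-1-methyl-3-[(3-methylbut-2-enoyl)oxy]-2-oxo-7-oxabicyclo[4.1.0]heptan-4-yl}hepta-1,5-dien-3-yl (2Z)-2-methylbut-2-enoate (CNP0333561.1) | C=C([C@H](CC=C(C)C)OC(=O)/C(C)=C\C)[C@@H]1C[C@@H]2O[C@]2(C)C(=O)[C@H]1OC(=O)C=C(C)C | target

**Count and risks**

Total step count: 16. Longest linear sequence: 11 steps (steps 3, 4, 5, 6, 7, 11, 12, 13, 14, 15, 16 from compound 5; the branch from compound 1 is equally long).

Steps most likely to fail:

Step 5. The iodine–magnesium exchange may stay incomplete in the presence of the amine and the lithium salts, the alkenylmagnesium may be quenched by proton transfer, or a butyl group of the magnesate may be transferred to the amide. The fallback sets out from 7, makes the two bonds in separate steps and closes the ring by metathesis at C2=C3 instead. Fráter–Seebach allylation of 7 (LiN(i-Pr)2, allyl bromide, THF, −78 to −15 °C) should give tert-butyl (2R,3S)-3-hydroxy-4-[methoxy(methyl)amino]-4-oxo-2-(prop-2-en-1-yl)butanoate F1. Addition of isopropenylmagnesium bromide (excess, THF, −20 to 0 °C) to the Weinreb amide should give tert-butyl (2R,3S)-3-hydroxy-5-methyl-4-oxo-2-(prop-2-en-1-yl)hex-5-enoate F2. Ring-closing metathesis (second-generation Grubbs catalyst, toluene, 80 °C) then closes the cyclohexenone, and the fallback comes back to the route at 9.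

Step 11. Capture of the hindered C5 radical by the α-branched alkenylnickel may be slow, the alkenylzinc may add in conjugate fashion to the ring enone or eliminate to an allene, and delivery trans to the C6 ester may be incomplete. The fallback sets out from 11 and 15 and joins them directly by metallaphotoredox decarboxylative alkenylation ([Ir(dF(CF3)ppy)2(dtbbpy)]PF6 1 mol %, NiCl2·glyme 10 mol %, 4,4′-di-tert-butyl-2,2′-bipyridine, Cs2CO3, DMSO, blue light, rt). The carboxylate is oxidised to the same C5 radical while the alkenyl bromide enters at nickel by oxidative addition, so neither a redox-active ester nor an organozinc reagent is present. This fallback makes no compound outside the list (F0) and comes back to the route at 18.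

Step 13. The angeloyl unit may isomerise from Z to E during acyl transfer, and acylation of the hindered carbinol may be slow. The fallback sets out from 19 and builds the ester by palladium-catalysed alkoxycarbonylation instead of acyl transfer ((Z)-2-bromobut-2-ene, CO 1 atm, PdCl2(PPh3)2, Et3N, DMF, 60 °C). The alkenyl bromide is carbonylated with retention of its geometry and the acylpalladium is taken up by the C8 alcohol, so no free angeloyl donor that could isomerise is involved. This fallback makes no compound outside the list (F0) and comes back to the route at 20.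

**Further compounds**

F1 | step 5 | tert-butyl (2R,3S)-3-hydroxy-4-[methoxy(methyl)amino]-4-oxo-2-(prop-2-en-1-yl)butanoate | CC(C)(C)OC(=O)[C@@H]([C@H](O)C(=O)N(C)OC)CC=C
F2 | step 5 | tert-butyl (2R,3S)-3-hydroxy-5-methyl-4-oxo-2-(prop-2-en-1-yl)hex-5-enoate | CC(C)(C)OC(=O)[C@@H]([C@H](O)C(=O)C(C)=C)CC=C
F0 | step 11 | none | none
F0 | step 13 | none | none
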